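**The question.** The flask is short of reagent, and what is asked is how strongly the rate of making target answers to the charge of free catalyst, read at a fixed conversion.

- apparent order in free catalyst when 20% of the starting material are converted (percent change of the rate of making target for one percent more free catalyst charged)

- Saturday's: starting material 0.20 mM; reagent 0.18 mM; free catalyst 0.48 µM; run made earlier
- flask: starting material 0.20 mM; reagent 0.120 mM; free catalyst 0.48 µM

Saturday's run (percent of the starting material charged)

| time / s | target / % | starting material / % |
|---|---|---|
| 10.0 | 16.1 | 84.5 |
| 25.0 | 32.3 | 68.6 |

(scatter of a reading: 0.3 percentage points)

- no earlier run changes the charge of free catalyst; that part of a forecast is a guess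

**The readings.** In Saturday's run target and starting material sum to 101% and then 101%, close to the charge, with 0.3 percentage points on each reading. Reagent was never read, so its side of the books is inferred, not measured.

**The ledger.** This reckoning takes one reagent per target. In the flask c(reagent), 0.120 mM, lies under c(starting material), 0.20 mM, so reagent is the limiting reagent and target stops at 60.0%. The claim, the percentage of the reagent charge booked for each percentage of starting material converted, is 1.67. At 20% conversion, target's entry therefore takes 33.3%, and the books leave c(reagent) at 0.0800 mM.

**Fixed conversion.** On these books both concentrations then follow conversion, not time, whatever the catalyst charge. A rate first order in free catalyst gives an order of one, and this reckoning commits to that. An entry of reagent that runs by the clock lies outside these books.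

**The forecast.** The forecast sets the order at 0.95, a little under this reckoning, within 0.6 to 1.2, and calls itself a guess: “no run varied the catalyst, so this is a guess”.

**The result.** The flask gives an order of 1.3, and reagent and dormant form, by their exchange step alone, relax with a half-life of 0.0716 min, shorter than the 0.268 min the flask takes to reach 20%.

    starting material + catalyst intermediate B → catalyst intermediate C (k = 2.40 × 10⁵ /M/s)
    catalyst intermediate D → free catalyst + target (k = 13.0 /s)
    catalyst intermediate A → released group + catalyst intermediate B (k = 950 /s)
    catalyst intermediate C → catalyst intermediate D (k = 37.0 /s)
    reagent ⇌ dormant form (K = 2.90, k = 0.120 /s)
    reagent + free catalyst ⇌ catalyst intermediate A (K = 30000 /M, k = 3.90 × 10⁵ /M/s)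

**Books closed.** At 0.200 min the flask holds 16.0% target, which the claim books as 26.7% of the reagent charge, or 0.0320 mM, and released group stands at 0.0324 mM. The books leave 0.0880 mM of reagent, yet free reagent is 0.0255 mM. In that gap stands the entry outside the books: dormant form, 0.0621 mM.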